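## The problem

- Target 12 is a 2-aryl-3-aroylbenzofuran. Ring A (the benzo ring, C3a to C7a) is fused to the furan ring B (O1, C2, C3). C2 carries the 4-hydroxyphenyl ring C. C3 carries, through the ketone carbon C8, the 2,4-dihydroxyphenyl ring D. C7 carries a second ketone carbon, C9, whose chain C10–C11 ends in the 4-hydroxyphenyl ring E.
- There is no stereocentre, so the task is purely regiochemical. Ring A is substituted at five of its six carbons, and the two acyl groups must end up at C3 and C7 and nowhere else on three electron-rich rings.
- C2, C3 and C4 are mutually crowded and the C8 ketone is twisted between two ortho-substituted rings. This argues for making the furan ring and the C3–C8 bond in one event, not for acylating a finished benzofuran.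
- The six phenolic hydroxyls, two of them hydrogen-bonded to ketones, make the free compound polar and prone to oxidation. The oxygens should therefore travel as ethers and be released together at the end, by a reagent that leaves both ketones and the saturated chain alone.
- Sensitive points on the way are an aldehyde C–H bond (decarbonylation under metal catalysis), an o-alkynylphenol (premature closure to a benzofuran without the C3 substituent) and electron-rich arenes (over-halogenation).
- The enabling feature is that C9 on C7 sits ortho to the C6 hydroxyl, a salicyloyl unit, and that C9–C10–C11–ring E is the anti-Markovnikov adduct of an aldehyde C–H bond across a 4-oxygenated styrene. A C7 aldehyde with a free C6 hydroxyl can therefore be hydroacylated under phenoxide chelation, and the directing hydroxyl is one the target keeps.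

## Retrosynthesis

**12 to 11.** The four O–CH3 bonds at C4 and on rings C, D (C4′) and E are cut. Tetramethyl ether 11 already has the two chelated hydroxyls (C6 and ring D C2′) free, so only unchelated aryl methyl ethers remain for the last step. Methyl ethers are preferred to benzyl ethers because they survive palladium, rhodium and hydride-forming conditions. The forward reaction must cleave four ethers without touching two ketones.

**11 to 9 and 10.** The C9–C10 bond is cut, giving salicylaldehyde-type benzofuran 9 and 4-methoxystyrene 10. The neighbouring cuts are weaker. A Friedel–Crafts acylation at C7 would have to distinguish C7 from C5. An aldol/hydrogenation sequence would need a C7 methyl ketone and two more steps. The hydroacylation adds ring E and both methylenes in one by-product-free step, using the C6 hydroxyl as a built-in directing group. The forward reaction must insert the styrene in the linear sense and avoid decarbonylation.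

**9 to 8.** The C6 and ring D C2′ hydroxyls are traced back to methyl ethers in pentamethyl ether 8. Both lie ortho to a carbonyl group and can be released together by chelation-directed dealkylation, so the directing hydroxyl needs no separate protecting group. The forward reaction must leave the C4 ether and the two para ethers, although extra cleavage would not be fatal.

**8 to 6 and 7.** The furan ring is opened at O1–C2 and the ketone is cut at C3–C8 and C8–C1′. This leads to o-alkynylphenol 6, aryl iodide 7 and one carbon from the gas phase, joined in a palladium-catalysed carbonylative annulation. Against a stepwise cyclisation and later C3 acylation, this forms the most crowded bond (C3–C8) in the ring-closing step and brings in ring D as a purchased iodide. The forward reaction must let acyl transfer outrun simple cyclisation.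

**6 to 3 and 4 (via 5).** The aryl–alkynyl bond is cut, giving iodide 3 and 4-ethynylanisole 4 (Sonogashira coupling). The phenol is carried as an acetate through the coupling (5) so that it cannot add to the alkyne under copper and palladium, and is released afterwards under mild base.

**3 to 1 (via 2).** The C–I bond and the acetate are removed, leading to commercial 2-hydroxy-4,6-dimethoxybenzaldehyde 1. Compound 1 already holds the future C7 carbon as the aldehyde, the future O1 as the phenol and both ring A ether oxygens. The forward iodination must go to the position next to the hydroxyl, not between the two methoxy groups.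

## Roads not taken

**Alternative 1:** Ring A is cut at C7a–C7, C6–C7, C4–C5 and C3a–C4, leaving a furan.
- Forward key step: diazoketone A2, 2-diazo-1-[4-(2,4-dimethoxybenzoyl)-5-(4-methoxyphenyl)furan-2-yl]ethan-1-one, undergoes Wolff rearrangement to a furylketene. This adds ethoxyacetylene A3 in a [2+2] sense. The cyclobutenone opens in a four-electron process, and the dienylketene closes onto the furan in a six-electron process and tautomerises to phenol A1, (2,4-dimethoxyphenyl)[6-ethoxy-4-hydroxy-2-(4-methoxyphenyl)-1-benzofuran-3-yl]methanone.
- Merits: the mechanism fixes the oxygenation pattern of ring A, with the hydroxyl at C4 and the ether at C6 and no regiochemical doubt. In this respect it is better than the chosen route, whose step 1 relies on a directing effect.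
- Weak points: A1 still has hydrogen at C7, so the whole C9–C11 chain and ring E remain to be attached by electrophilic acylation, where C5 and C7 compete. The free hydroxyl is at C4, not C6, so neither a Fries-type nor a chelation-directed process points to C7. A2 is a trisubstituted furan that needs its own multistep synthesis and a diazo transfer. The C6 ethyl ether is a sixth ether of a different kind.
- Comparison: clearly longer for this target. The chosen plan sets against the regiochemical certainty of A1 the fact that 1 is bought with the C7 carbon and all ring A oxygens in place, so ring A needs no construction.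

**Alternative 2:** The furan ring and the C3 ketone are cut (O1–C2, C3–C8, C8–C1′) with the C7 chain already present.
- Forward key step: alkynylphenol A5, 1-{2-hydroxy-4,6-dimethoxy-3-[(4-methoxyphenyl)ethynyl]phenyl}-3-(4-methoxyphenyl)propan-1-one, aryl iodide 7 and one carbon from the gas phase are joined by zerovalent palladium to give the hexamethyl ether A4 of the target.
- Merits: this is the annulation of step 5, moved to the last C–C bond-forming position. The chain would come from a classical aldol condensation and hydrogenation, so the linear/branched question of the chosen key step never arises and no selective ether cleavage is needed. For the C9–C10 bond this road is the safer one.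
- Weak points: the dihydrochalcone must be carried through iodination (ring E is a second electron-rich arene), protection, coupling and deprotection. The enone must be reduced before iodide and alkyne are present, which fixes a fully linear order. The last step must cleave six ethers. The step count is the same, not lower.
- Comparison: equal in length and lower in risk at one bond. The chosen plan sets against this its convergence: ring E arrives in the penultimate step from the common aldehyde 9 by an addition without by-products, so ring E analogues cost two steps each. Its fallback for the key step (organomagnesium addition to 9 and oxidation) recovers most of the certainty of A4 at the cost of one step.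

**Alternative 3:** Ring D is cut at C1′–C2′ and C5′–C6′.
- Forward key step: ynone A7, 1-{4,6-dimethoxy-2-(4-methoxyphenyl)-7-[3-(4-methoxyphenyl)propanoyl]-1-benzofuran-3-yl}prop-2-yn-1-one, and diene A8, 1,3-dimethoxy-1-(trimethylsilyloxy)buta-1,3-diene, combine in a [4+2] cycloaddition. Acid work-up aromatises the adduct to the 2-hydroxy-4-methoxyphenyl ketone A6.
- Merits: the polarisation of both partners fixes the orientation, and ring D arrives with its ortho hydroxyl free and its para oxygen methylated. That is the pattern step 6 of the chosen route must produce by selective cleavage, so on this point the alternative is better.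
- Weak points: ring D is an ordinary resorcinol ring that can be bought as 7. Building it requires A7, whose propynoyl group must be placed on the crowded C3 by a separate sequence, and the ynone is a reactive acceptor. A8 is moisture-sensitive. The route is several steps longer.
- Comparison: the chosen plan installs ring D, C8 and the furan ring in one step (step 5). Imperfect selectivity in step 6 is tolerable because every ether falls in step 8.

Key step: step 7

## Route

Step 1
Reactants: 1 2-hydroxy-4,6-dimethoxybenzaldehyde
Product: 2 2-hydroxy-3-iodo-4,6-dimethoxybenzaldehyde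
Conditions: BnMe3N+ ICl2− (1.05 equiv), NaHCO3, CH2Cl2–MeOH, rt
Reagents that add atoms: benzyltrimethylammonium dichloroiodate, C[N+](C)(C)Cc1ccccc1.Cl[I-]Cl
Why: Electrophilic aromatic iodination of a phenol; the position between the hydroxyl and the C4 methoxy group is ortho to the free phenol and less hindered than the position between the two methoxy groups, and one equivalent of this mild iodinating salt should stop at the mono-iodide.

Step 2
Reactants: 2 2-hydroxy-3-iodo-4,6-dimethoxybenzaldehyde
Product: 3 2-formyl-6-iodo-3,5-dimethoxyphenyl acetate
Conditions: Ac2O, pyridine, DMAP (cat.), 0 °C → rt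
Reagents that add atoms: acetic anhydride, CC(=O)OC(C)=O
Why: Nucleophile-catalysed O-acetylation of a phenol; the acetate masks the hydroxyl so that it cannot add to the alkyne during the coupling that follows.

Step 3
Reactants: 3 2-formyl-6-iodo-3,5-dimethoxyphenyl acetate; 4 4-ethynylanisole
Product: 5 2-formyl-3,5-dimethoxy-6-[(4-methoxyphenyl)ethynyl]phenyl acetate
Conditions: PdCl2(PPh3)2 (cat.), CuI (cat.), Et3N, THF (degassed), 50 °C
Reagents that add atoms: none
Why: Sonogashira coupling of an aryl iodide with a terminal alkyne; the iodide reacts despite its two ortho substituents, the aldehyde and the aryl acetate are inert to the tertiary amine, and the alkyne is meta to the aldehyde so no cyclisation onto it is possible.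

Step 4
Reactants: 5 2-formyl-3,5-dimethoxy-6-[(4-methoxyphenyl)ethynyl]phenyl acetate
Product: 6 2-hydroxy-4,6-dimethoxy-3-[(4-methoxyphenyl)ethynyl]benzaldehyde
Conditions: K2CO3 (cat.), MeOH–THF, 0 °C
Reagents that add atoms: none
Why: Base-catalysed methanolysis (transesterification) of an activated aryl acetate; at 0 °C and without copper or palladium the liberated phenol should not add to the alkyne.

Step 5
Reactants: 6 2-hydroxy-4,6-dimethoxy-3-[(4-methoxyphenyl)ethynyl]benzaldehyde; 7 1-iodo-2,4-dimethoxybenzene
Product: 8 3-(2,4-dimethoxybenzoyl)-4,6-dimethoxy-2-(4-methoxyphenyl)-1-benzofuran-7-carbaldehyde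
Conditions: Pd(PPh3)4 (cat.), K2CO3, CO (1 atm), MeCN, 45 °C
Reagents that add atoms: carbon monoxide, [C-]#[O+]
Why: Palladium-catalysed carbonylative annulation of an o-alkynylphenol with an aryl iodide; oxidative addition of 7 to zerovalent palladium and CO insertion give an aroyl complex of divalent palladium that activates the alkyne for anti attack of the phenoxide (5-endo-dig, O1–C2), and reductive elimination forms C3–C8. The electron-rich iodide favours CO insertion over direct arylation.

Step 6
Reactants: 8 3-(2,4-dimethoxybenzoyl)-4,6-dimethoxy-2-(4-methoxyphenyl)-1-benzofuran-7-carbaldehyde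
Product: 9 6-hydroxy-3-(2-hydroxy-4-methoxybenzoyl)-4-methoxy-2-(4-methoxyphenyl)-1-benzofuran-7-carbaldehyde
Conditions: BCl3 (4 equiv), CH2Cl2, −78 → 0 °C; then H2O
Reagents that add atoms: none
Why: Chelation-directed Lewis-acid dealkylation; BCl3 bridges a carbonyl oxygen and the ether oxygen ortho to it in a six-membered chelate, so only the C6 ether (next to the aldehyde) and the ring D C2′ ether (next to C8) should lose methyl. The C4 ether would need a seven-membered chelate and the para ethers have none, and any extra cleavage would be harmless because all ethers fall in step 8.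

Step 7
Reactants: 9 6-hydroxy-3-(2-hydroxy-4-methoxybenzoyl)-4-methoxy-2-(4-methoxyphenyl)-1-benzofuran-7-carbaldehyde; 10 4-methoxystyrene
Product: 11 1-[6-hydroxy-3-(2-hydroxy-4-methoxybenzoyl)-4-methoxy-2-(4-methoxyphenyl)-1-benzofuran-7-yl]-3-(4-methoxyphenyl)propan-1-one
Conditions: [Rh(cod)Cl]2 (5 mol %; cod = 1,5-cyclooctadiene), 1,1'-bis(diphenylphosphino)ferrocene (10 mol %), Na2CO3 (20 mol %), 10 (3 equiv), toluene, 100 °C
Reagents that add atoms: none
Why: Chelation-assisted rhodium-catalysed alkene hydroacylation, the closest known reaction type being the intermolecular hydroacylation of terminal alkenes and vinylarenes with salicylaldehydes. Carbonate deprotonates the C6 hydroxyl, the phenoxide binds monovalent rhodium, and oxidative addition of the C7 formyl C–H bond gives a five-membered acyl hydride chelate of trivalent rhodium, in which the bound phenoxide holds the acyl group and retards decarbonylation. Alkene 10 coordinates and inserts into the Rh–H bond; insertion that puts rhodium on the terminal carbon gives the linear alkyl, and C–C reductive elimination forms C9–C10 and returns monovalent rhodium. No ring is closed and no stereocentre is formed. The selectivity needed is linear over branched: benzylic insertion is reversible by β-hydride elimination, its reductive elimination is slowed because the acyl group is flanked on both sides (C6–O–Rh and C7a–O1), the 4-methoxy group of 10 lowers the stability of a benzylic rhodium alkyl, and the wide-bite-angle bisphosphine crowds the metal further. Chemoselectivity comes from the substrate, since only the C6 hydroxyl is ortho to the aldehyde; the ring D hydroxy ketone can bind rhodium reversibly but offers no C–H bond to activate. Product 11 keeps the C6 hydroxyl that the target needs, so no directing group is added or removed.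

Step 8
Reactants: 11 1-[6-hydroxy-3-(2-hydroxy-4-methoxybenzoyl)-4-methoxy-2-(4-methoxyphenyl)-1-benzofuran-7-yl]-3-(4-methoxyphenyl)propan-1-one
Product: 12 1-[3-(2,4-dihydroxybenzoyl)-4,6-dihydroxy-2-(4-hydroxyphenyl)-1-benzofuran-7-yl]-3-(4-hydroxyphenyl)propan-1-one
Conditions: BBr3 (excess), CH2Cl2, −78 °C → rt; then MeOH, H2O
Reagents that add atoms: none
Why: Exhaustive Lewis-acid cleavage of aryl methyl ethers; BBr3 binds each ether oxygen and bromide removes the methyl group, while the two ketones, the benzofuran and the saturated chain offer nothing that BBr3 attacks, and hydrolysis on work-up releases the hexaphenol.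

## Compound list

1 | 2-hydroxy-4,6-dimethoxybenzaldehyde | COc1cc(O)c(C=O)c(OC)c1 | starting material
2 | 2-hydroxy-3-iodo-4,6-dimethoxybenzaldehyde | COc1cc(OC)c(I)c(O)c1C=O | intermediate
3 | 2-formyl-6-iodo-3,5-dimethoxyphenyl acetate | CC(=O)Oc1c(I)c(OC)cc(OC)c1C=O | intermediate
4 | 4-ethynylanisole (1-ethynyl-4-methoxybenzene) | COc1ccc(C#C)cc1 | starting material
5 | 2-formyl-3,5-dimethoxy-6-[(4-methoxyphenyl)ethynyl]phenyl acetate | CC(=O)Oc1c(C#Cc2ccc(OC)cc2)c(OC)cc(OC)c1C=O | intermediate
6 | 2-hydroxy-4,6-dimethoxy-3-[(4-methoxyphenyl)ethynyl]benzaldehyde | COc1ccc(cc1)C#Cc1c(O)c(C=O)c(OC)cc1OC | intermediate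
7 | 1-iodo-2,4-dimethoxybenzene | COc1ccc(I)c(OC)c1 | starting material
8 | 3-(2,4-dimethoxybenzoyl)-4,6-dimethoxy-2-(4-methoxyphenyl)-1-benzofuran-7-carbaldehyde | COc1ccc(cc1)-c1oc2c(C=O)c(OC)cc(OC)c2c1C(=O)c1ccc(OC)cc1OC | intermediate
9 | 6-hydroxy-3-(2-hydroxy-4-methoxybenzoyl)-4-methoxy-2-(4-methoxyphenyl)-1-benzofuran-7-carbaldehyde | COc1ccc(cc1)-c1oc2c(C=O)c(O)cc(OC)c2c1C(=O)c1ccc(OC)cc1O | intermediate
10 | 4-methoxystyrene (1-ethenyl-4-methoxybenzene) | C=Cc1ccc(OC)cc1 | starting material
11 | 1-[6-hydroxy-3-(2-hydroxy-4-methoxybenzoyl)-4-methoxy-2-(4-methoxyphenyl)-1-benzofuran-7-yl]-3-(4-methoxyphenyl)propan-1-one | COc1ccc(CCC(=O)c2c(O)cc(OC)c3c(C(=O)c4ccc(OC)cc4O)c(-c4ccc(OC)cc4)oc23)cc1 | intermediate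
12 | 1-[3-(2,4-dihydroxybenzoyl)-4,6-dihydroxy-2-(4-hydroxyphenyl)-1-benzofuran-7-yl]-3-(4-hydroxyphenyl)propan-1-one | O=C(CCc1ccc(O)cc1)c1c(O)cc(O)c2c(C(=O)c3ccc(O)cc3O)c(-c3ccc(O)cc3)oc12 | target

## Step count and least certain steps

Total step count: 8. Longest linear sequence: 8 steps (1 to 12); compounds 4, 7 and 10 enter as purchased building blocks.

**Step 7 (key step).**
- Risk: loss of regiocontrol in the hydride insertion. A vinylarene can place rhodium on the benzylic carbon, and if reductive elimination from that alkyl competes, the branched ketone forms beside the linear one.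
- Further risks: the doubly ortho-substituted acyl rhodium hydride may decarbonylate before the alkene inserts, and the ring D hydroxy ketone may hold part of the catalyst in an unproductive chelate.
- Fallback: this sets out from 9 and abandons C–H activation for carbonyl addition. Aldehyde 9 is treated with an excess of purchased 4-MeOC6H4CH2CH2MgBr (THF, −78 → 0 °C). The first two equivalents deprotonate the phenols, and the hindered C8 ketone, deactivated as its magnesium phenoxide chelate, should not be attacked. This gives the racemic benzylic alcohol (2-hydroxy-4-methoxyphenyl){6-hydroxy-7-[1-hydroxy-3-(4-methoxyphenyl)propyl]-4-methoxy-2-(4-methoxyphenyl)-1-benzofuran-3-yl}methanone F1. Oxidation of this o-hydroxybenzylic alcohol with activated MnO2 (CH2Cl2, rt) removes the stereocentre and comes back to the route at 11.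

**Step 5.**
- Risk: the acyl transfer may be outrun by simple cyclisation to the benzofuran without the C3 substituent, by non-carbonylative arylation, or by O-aroylation of the phenol. The phenoxide ortho to the aldehyde is a weak nucleophile and iodide 7 is ortho-substituted.
- Fallback: this sets out from 6 and separates ring closure from ketone formation. Iodocyclisation of 6 (I2, NaHCO3, MeCN, rt) gives 3-iodo-4,6-dimethoxy-2-(4-methoxyphenyl)-1-benzofuran-7-carbaldehyde F2. A carbonylative Suzuki–Miyaura coupling of F2 with purchased (2,4-dimethoxyphenyl)boronic acid (PdCl2(PPh3)2, K2CO3, CO 1 atm, anisole, 80 °C) then forms C3–C8 and C8–C1′ and comes back to the route at 8.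

**Step 1.**
- Risk: iodination at the position between the two methoxy groups, or a second iodination. Both free ring positions are activated by three oxygen substituents and the preference for the site next to the hydroxyl rests on analogy.
- Fallback: this sets out from 4, introduces the aldehyde last and replaces steps 1 to 5.
  - Sonogashira coupling of 4 with purchased 2-iodo-1,3,5-trimethoxybenzene (symmetrical, so no regiochemical question) gives 1,3,5-trimethoxy-2-[(4-methoxyphenyl)ethynyl]benzene F3.
  - Iodocyclisation (I2, CH2Cl2, rt) with loss of one O-methyl group gives 3-iodo-4,6-dimethoxy-2-(4-methoxyphenyl)-1-benzofuran F4.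
  - The carbonylative Suzuki–Miyaura coupling described above gives (2,4-dimethoxyphenyl)[4,6-dimethoxy-2-(4-methoxyphenyl)-1-benzofuran-3-yl]methanone F5.
  - Vilsmeier–Haack formylation (POCl3, DMF) comes back to the route at 8. It is expected at C7, the less hindered of the two activated ring A positions and the usual site of electrophilic attack in 4,6-dimethoxybenzofurans.
- The sequence is one step shorter on paper, but it moves the regiochemical question to a late formylation and puts the carbonylative coupling on a very hindered iodide. For that reason it is held in reserve.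

**Step 8.**
- Risk: incomplete cleavage of one or more of the four ethers, or degradation and difficult isolation of the air-sensitive hexaphenol after long exposure of the complete skeleton to BBr3.
- Fallback: this sets out from 9 and inverts the order of deprotection and chain attachment.
  - BBr3 (CH2Cl2, −78 °C → rt) on 9, which has only three ethers and no chain, gives 3-(2,4-dihydroxybenzoyl)-4,6-dihydroxy-2-(4-hydroxyphenyl)-1-benzofuran-7-carbaldehyde F6.
  - The rhodium hydroacylation of step 7 is then run on F6 with purchased 4-acetoxystyrene in 1,4-dioxane. This gives 4-{3-[3-(2,4-dihydroxybenzoyl)-4,6-dihydroxy-2-(4-hydroxyphenyl)-1-benzofuran-7-yl]-3-oxopropyl}phenyl acetate F7.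
  - Methanolysis (K2CO3 cat., MeOH, rt), which also erases any acetyl migration among the phenols, comes back to the route at the target 12.

## Further compounds

F1 | step 7 | (2-hydroxy-4-methoxyphenyl){6-hydroxy-7-[1-hydroxy-3-(4-methoxyphenyl)propyl]-4-methoxy-2-(4-methoxyphenyl)-1-benzofuran-3-yl}methanone (racemic) | COc1ccc(CCC(O)c2c(O)cc(OC)c3c(C(=O)c4ccc(OC)cc4O)c(-c4ccc(OC)cc4)oc23)cc1
F2 | step 5 | 3-iodo-4,6-dimethoxy-2-(4-methoxyphenyl)-1-benzofuran-7-carbaldehyde | COc1ccc(cc1)-c1oc2c(C=O)c(OC)cc(OC)c2c1I
F3 | step 1 | 1,3,5-trimethoxy-2-[(4-methoxyphenyl)ethynyl]benzene | COc1ccc(cc1)C#Cc1c(OC)cc(OC)cc1OC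
F4 | step 1 | 3-iodo-4,6-dimethoxy-2-(4-methoxyphenyl)-1-benzofuran | COc1ccc(cc1)-c1oc2cc(OC)cc(OC)c2c1I
F5 | step 1 | (2,4-dimethoxyphenyl)[4,6-dimethoxy-2-(4-methoxyphenyl)-1-benzofuran-3-yl]methanone | COc1ccc(cc1)-c1oc2cc(OC)cc(OC)c2c1C(=O)c1ccc(OC)cc1OC
F6 | step 8 | 3-(2,4-dihydroxybenzoyl)-4,6-dihydroxy-2-(4-hydroxyphenyl)-1-benzofuran-7-carbaldehyde | O=Cc1c(O)cc(O)c2c(C(=O)c3ccc(O)cc3O)c(-c3ccc(O)cc3)oc12
F7 | step 8 | 4-{3-[3-(2,4-dihydroxybenzoyl)-4,6-dihydroxy-2-(4-hydroxyphenyl)-1-benzofuran-7-yl]-3-oxopropyl}phenyl acetate | CC(=O)Oc1ccc(CCC(=O)c2c(O)cc(O)c3c(C(=O)c4ccc(O)cc4O)c(-c4ccc(O)cc4)oc23)cc1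
A1 | alternative 1 | (2,4-dimethoxyphenyl)[6-ethoxy-4-hydroxy-2-(4-methoxyphenyl)-1-benzofuran-3-yl]methanone | CCOc1cc(O)c2c(C(=O)c3ccc(OC)cc3OC)c(-c3ccc(OC)cc3)oc2c1
A2 | alternative 1 | 2-diazo-1-[4-(2,4-dimethoxybenzoyl)-5-(4-methoxyphenyl)furan-2-yl]ethan-1-one | COc1ccc(cc1)-c1oc(cc1C(=O)c1ccc(OC)cc1OC)C(=O)C=[N+]=[N-]
A3 | alternative 1 | ethoxyacetylene (ethoxyethyne) | CCOC#C
A4 | alternative 2 | 1-[3-(2,4-dimethoxybenzoyl)-4,6-dimethoxy-2-(4-methoxyphenyl)-1-benzofuran-7-yl]-3-(4-methoxyphenyl)propan-1-one | COc1ccc(CCC(=O)c2c(OC)cc(OC)c3c(C(=O)c4ccc(OC)cc4OC)c(-c4ccc(OC)cc4)oc23)cc1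
A5 | alternative 2 | 1-{2-hydroxy-4,6-dimethoxy-3-[(4-methoxyphenyl)ethynyl]phenyl}-3-(4-methoxyphenyl)propan-1-one | COc1ccc(CCC(=O)c2c(OC)cc(OC)c(C#Cc3ccc(OC)cc3)c2O)cc1
A6 | alternative 3 | 1-[3-(2-hydroxy-4-methoxybenzoyl)-4,6-dimethoxy-2-(4-methoxyphenyl)-1-benzofuran-7-yl]-3-(4-methoxyphenyl)propan-1-one | COc1ccc(CCC(=O)c2c(OC)cc(OC)c3c(C(=O)c4ccc(OC)cc4O)c(-c4ccc(OC)cc4)oc23)cc1
A7 | alternative 3 | 1-{4,6-dimethoxy-2-(4-methoxyphenyl)-7-[3-(4-methoxyphenyl)propanoyl]-1-benzofuran-3-yl}prop-2-yn-1-one | COc1ccc(CCC(=O)c2c(OC)cc(OC)c3c(C(=O)C#C)c(-c4ccc(OC)cc4)oc23)cc1
A8 | alternative 3 | 1,3-dimethoxy-1-(trimethylsilyloxy)buta-1,3-diene | COC(=C)C=C(OC)O[Si](C)(C)C
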